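Slowness sits at the end of the chain. Released group leaves with a half-life of 0.28 min, longer than the forward half-lives of substrate by binding, 0.11 min as charged in larch, and of open intermediate by splitting, 0.053 min. Carrying-off is therefore the rate-limiting step on the way to target.

    released group → by-product carried off (k1 = 0.042 /s)
    open intermediate ⇌ target + released group (K2 = 0.23 M, k2 = 0.22 /s)
    substrate + partner ⇌ open intermediate (K3 = 250 /M, k3 = 0.68 /M/s)
    open intermediate + capture agent → trapped intermediate (k4 = 1.0 /M/s)

| setting | larch | cedar | oak | maple |
|---|---|---|---|---|
| substrate | 0.074 M | 0.074 M (fed, over 2.00 min) | 0.074 M | 0.074 M |
| partner | 0.148 M | 0.148 M | 0.148 M (fed, over 2.00 min) | 0.148 M |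
| capture agent | 3.70 mM | 3.70 mM | 3.70 mM | 3.70 mM |
| time | 2.5 min | 2.5 min | 2.5 min |  |
| remark | everything together in a closed stirred flask, run for 2.5 min | a stirred flask in which substrate is dosed at a steady rate over 2.00 min without added volume, worked up at 2.5 min | all but partner at the start; partner goes in evenly over 2.00 min, the run ends at 2.5 min | one stirred flow tank at steady state, fed with the mixture as stated, mean residence time 2.5 min |

- the set-up with the highest amount of target at the outlet or at the end, in percent of the substrate put in ("none" if the first two lie within 2 percentage points) (larch / cedar / oak / maple / none)
- amount of target at the outlet or at the end, in percent of the substrate put in, larch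
- amount of target at the outlet or at the end, in percent of the substrate put in, cedar
- amount of target at the outlet or at the end, in percent of the substrate put in, oak
- amount of target at the outlet or at the end, in percent of the substrate put in, maple

By my reckoning, open intermediate stands near c_target·c_released/K2, since it splits and re-forms quickly. With c_target near the substrate charge, it holds 0.322 of a unit per unit of released group, and this pool drains through released group. Unfinished material therefore waits on the drain life, (one + cA/K2)/k1 = 0.524 min. The deciding number is the run time counted in drain lives: D = 4.77.

A power of ten costs 2.3 lives, so larch falls 2.07 powers of ten, to 0.851% unfinished. Averaging the same decay over a steady feed leaves 9.89% in cedar. In oak, substrate needs the first 1.00 min of partner feed, which leaves 2.56%. The tank maple replaces the exponential with one over one plus D, leaving 17.3%.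

One number is not quite enough. Oak's window of 1.00 min is shorter than its feed of 2.00 min, so the reckoned 1.7 percentage points between oak and larch is a low figure beside the margin of 2 points. I commit to larch.

The forecast differs on that choice: 97.2%, 90.3%, 96.3%, 81.8%, best none, holding that “larch and oak finish nearly complete and within 2 points of each other”.

| Flask | Reckoned unfinished | Target found |
|---|---|---|
| larch | 0.851% | 96.8% |
| cedar | 9.89% | 90.6% |
| oak | 2.56% | 93.6% |
| maple | 17.3% | 81.8% |

The best is larch, ahead of oak by 3.2 points. The carrying-off of released group is the largest single effect on larch: without it, larch gives 76.0% against 96.8%. The time left after the feed is worth a factor of 0.385 in drain lives. Substrate plus open intermediate in oak falls to a factor of 0.371 over that time, and in cedar to a factor of 0.349.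

The numbers stand for no real mixture; the rest is arithmetic.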